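**Plan**

- Retrosynthesis: the 4'-O-MOM group comes off last. Ring A is then cut at C7–C8 and C5–C6, leaving pyranone ester 13 (ring C with ring B attached, its 2-methyl group as C8 and its 3-CO2Me as C5) and the C6–C7 acyl unit 18, which already carries the prenyl group.
- Enabling feature: ring A bears oxygen on C5, C7 and C8a (a polyketide 1,3,5-pattern) and the prenylated C6 lies between C5 and C7. Both C5 and C7 can therefore come from carboxyl-level carbons on either side of one prenyl-bearing CH2.
- Pyranone 13 is cut at its ring CH (C2 of the isoflavone, from an amide acetal) and at the bond from C4 to the ester-bearing carbon (C-acylation of methyl acetoacetate by arylacetyl chloride 10).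
- Ring B comes from 2,4-dihydroxybenzaldehyde by C3-prenylation, O-protection and one-carbon homologation.
- Forward order: ring B (steps 1–5), ring C as the 4-pyranone (steps 6–7), acyl partner (steps 8–9), ring A by acylation and Claisen closure (step 10), deprotection (step 11).
- Stereochemistry: the target has no stereocentre and no stereogenic double bond, so nothing needs to be controlled.

Key step: step 10

Remarks on the chemistry:
- Ar = 2-methoxy-4-(methoxymethoxy)-3-(3-methylbut-2-en-1-yl)phenyl throughout.
- Tricarbonyl 11 will exist largely as an enol and is drawn in the keto form.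
- The acyl partner is used as its N-methoxy-N-methylamide 18 rather than as methyl ester 17. A stabilised dienolate is acylated only sluggishly by a methyl ester, and the acidic ketone released at once would quench dienolate that has not yet reacted.

**Route**

Step 1
Reactants: 1 2,4-dihydroxybenzaldehyde; 2 prenyl bromide (1-bromo-3-methylbut-2-ene)
Product: 3 2,4-dihydroxy-3-(3-methylbut-2-en-1-yl)benzaldehyde
Conditions: KOH (10% aq.), 0 °C → rt
Reagents that add atoms: none
Why: Direct C-prenylation of the resorcinol dianion in water, where the solvated phenoxide oxygens react at carbon, mainly at C3 between the two oxygens; this is a known alkylation of acylresorcinols, expected to be modest, with the C5 and O-prenyl isomers removed by chromatography.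

Step 2
Reactants: 3 2,4-dihydroxy-3-(3-methylbut-2-en-1-yl)benzaldehyde
Product: 4 2-hydroxy-4-(methoxymethoxy)-3-(3-methylbut-2-en-1-yl)benzaldehyde
Conditions: MOMCl (1.1 equiv), K2CO3, acetone, rt
Reagents that add atoms: chloromethyl methyl ether, COCCl
Why: Williamson-type etherification; the 4-OH is the more acidic, non-chelated phenol while the 2-OH is held in a hydrogen bond to the aldehyde, so mono-protection at O4 is expected.

Step 3
Reactants: 4 2-hydroxy-4-(methoxymethoxy)-3-(3-methylbut-2-en-1-yl)benzaldehyde
Product: 5 2-methoxy-4-(methoxymethoxy)-3-(3-methylbut-2-en-1-yl)benzaldehyde (Ar-CHO)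
Conditions: MeI, K2CO3, DMF, 45 °C
Reagents that add atoms: iodomethane, CI
Why: Williamson O-methylation of the remaining chelated phenol under slightly more forcing conditions; no other acidic site is present.

Step 4
Reactants: 5 2-methoxy-4-(methoxymethoxy)-3-(3-methylbut-2-en-1-yl)benzaldehyde
Product: 7 2-Ar-acetonitrile, via N-formyl vinyl sulfone 6 (not isolated)
Conditions: TosMIC, t-BuOK, DME, –40 °C; then MeOH, reflux
Reagents that add atoms: p-toluenesulfonylmethyl isocyanide (TosMIC), Cc1ccc(cc1)S(=O)(=O)C[N+]#[C-]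
Why: Van Leusen reductive cyanation: the TosMIC anion adds to the aldehyde, the oxazoline opens to formamide 6, and methanolysis with loss of sulfinate gives the homologous nitrile under base-only conditions that leave the MOM ether and the prenyl group untouched.

Step 5
Reactants: 7 2-Ar-acetonitrile
Product: 8 2-Ar-acetic acid
Conditions: KOH, EtOH/H2O, reflux; then 1 M HCl to pH 3, 0 °C
Reagents that add atoms: water, O; potassium hydroxide, [K+].[OH-]
Why: Alkaline nitrile hydrolysis; the aryl MOM ether, the methyl ether and the trisubstituted alkene are stable to hydroxide, and brief cold acidification avoids acetal cleavage.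

Step 6
Reactants: 8 2-Ar-acetic acid; 9 methyl acetoacetate
Product: 11 methyl 2-acetyl-4-Ar-3-oxobutanoate, via acid chloride 10 (not isolated)
Conditions: Me2C=C(Cl)NMe2 (1.1 equiv), CH2Cl2, 0 °C → rt; then added to 9, MgCl2, pyridine, CH2Cl2, 0 °C → rt; cold aq. citric acid
Reagents that add atoms: none
Why: The α-chloroenamine forms the acid chloride without HCl, so the MOM acetal survives; C-acylation of the magnesium chelate of methyl acetoacetate (MgCl2/amine Claisen-type acylation) then gives the 2-acyl-3-oxo ester and not the enol ester.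

Step 7
Reactants: 11 methyl 2-acetyl-4-Ar-3-oxobutanoate
Product: 13 methyl 5-Ar-2-methyl-4-oxo-4H-pyran-3-carboxylate, via enaminone 12 (not isolated)
Conditions: Me2NCH(OMe)2 (1.5 equiv), toluene, 80 °C; then AcOH, 60 °C
Reagents that add atoms: N,N-dimethylformamide dimethyl acetal, COC(OC)N(C)C
Why: Amide acetal condensation at the aryl-activated benzylic methylene (preferred over the acetyl methyl) gives enaminone 12, and the enol oxygen of the acetyl group then displaces dimethylamine by 6-endo addition–elimination to close the 4-pyranone, as in the deoxybenzoin-to-isoflavone condensation and the pyranone annulation of 2-acyl-1,3-dicarbonyl compounds.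

Step 8
Reactants: 14 2-methylbut-3-en-2-ol; 15 trimethyl orthoacetate
Product: 17 methyl 5-methylhex-4-enoate, via ketene acetal 16 (not isolated)
Conditions: MeC(OMe)3 (5 equiv), EtCO2H (cat.), 110 → 140 °C, MeOH distilled off
Reagents that add atoms: none
Why: Johnson–Claisen rearrangement: acid-catalysed exchange gives ketene acetal 16, whose [3,3]-sigmatropic shift delivers the γ,δ-unsaturated ester with the trisubstituted alkene.

Step 9
Reactants: 17 methyl 5-methylhex-4-enoate
Product: 18 N-methoxy-N,5-dimethylhex-4-enamide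
Conditions: MeNH(OMe)·HCl (1.5 equiv), i-PrMgCl (3 equiv), THF, –20 → 0 °C
Reagents that add atoms: N,O-dimethylhydroxylamine hydrochloride, CNOC.Cl
Why: Standard ester-to-Weinreb-amide aminolysis by the chloromagnesium amide of N,O-dimethylhydroxylamine; the isolated alkene is inert.

Step 10
Reactants: 13 methyl 5-Ar-2-methyl-4-oxo-4H-pyran-3-carboxylate; 18 N-methoxy-N,5-dimethylhex-4-enamide
Product: 20 3-Ar-5,7-dihydroxy-6-(3-methylbut-2-en-1-yl)-4H-chromen-4-one, via keto ester 19 (not isolated)
Conditions: LiN(i-Pr)2 (1.1 equiv), THF, –78 °C; 18 (1.2 equiv), –78 → –20 °C; LiN(i-Pr)2 (3.5 equiv), –78 °C → rt; AcOH, –78 °C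
Reagents that add atoms: none
Why: Proposed new method: the hindered amide base removes a proton from the 2-methyl group (vinylogous to C4=O and to the 3-ester), and the dienolate adds through its exocyclic carbon to amide 18 to give a chelated adduct (bond C7–C8). The second charge of base collapses the adduct to the enolate of keto ester 19 and deprotonates the prenyl-bearing C6; this carbanion attacks the 3-CO2Me group (bond C5–C6), methoxide leaves, and the cyclic triketone tautomerises to aromatic ring A. The closest known chemistry is acylation of lateral o-toluate anions followed by base-mediated Claisen cyclisation of 2-(2-oxoalkyl)benzoates to naphthalene-1,3-diols (Staunton–Weinreb-type annulation), so far not applied to a 4-pyranone-3-carboxylate. Ring A closes in a 6-exo-trig mode (enolate carbon onto the ester carbonyl) that becomes irreversible on aromatisation; no stereocentre is formed. The step needs deprotonation of the methyl group in preference to addition at the pyranone CH or C2 (hindered base at –78 °C, and the anionic ring is no longer electrophilic) and closure through carbon, not through the enolate oxygen (secured by forming the C6 carbanion of the dianion); the chelated adduct also keeps the acidic ketone from being released while unreacted dienolate is present. C6 enters already prenylated between the two new oxygens, so no 6- versus 8-prenyl question arises, and the 5- and 7-hydroxyls appear as phenoxides that need no protection.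

Step 11
Reactants: 20 3-Ar-5,7-dihydroxy-6-(3-methylbut-2-en-1-yl)-4H-chromen-4-one
Product: 21 2'-methoxylupalbigenin
Conditions: HCl (2 M aq.), MeOH, 40 °C
Reagents that add atoms: none
Why: Acid-catalysed acetal exchange (MOM cleavage) under mild conditions chosen to stay below the threshold for acid-mediated cyclisation of the o-prenylphenols to chromans.

**Compound list**

1 | 2,4-dihydroxybenzaldehyde | O=Cc1ccc(O)cc1O | starting material
2 | prenyl bromide (1-bromo-3-methylbut-2-ene) | CC(C)=CCBr | starting material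
3 | 2,4-dihydroxy-3-(3-methylbut-2-en-1-yl)benzaldehyde | O=Cc1ccc(O)c(CC=C(C)C)c1O | intermediate
4 | 2-hydroxy-4-(methoxymethoxy)-3-(3-methylbut-2-en-1-yl)benzaldehyde | O=Cc1ccc(OCOC)c(CC=C(C)C)c1O | intermediate
5 | 2-methoxy-4-(methoxymethoxy)-3-(3-methylbut-2-en-1-yl)benzaldehyde | O=Cc1ccc(OCOC)c(CC=C(C)C)c1OC | intermediate
6 | N-(2-Ar-1-tosylethenyl)formamide (alkene geometry not controlled) | O=CNC(=Cc1ccc(OCOC)c(CC=C(C)C)c1OC)S(=O)(=O)c1ccc(C)cc1 | intermediate
7 | 2-Ar-acetonitrile | N#CCc1ccc(OCOC)c(CC=C(C)C)c1OC | intermediate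
8 | 2-Ar-acetic acid | OC(=O)Cc1ccc(OCOC)c(CC=C(C)C)c1OC | intermediate
9 | methyl acetoacetate | COC(=O)CC(C)=O | starting material
10 | 2-Ar-acetyl chloride | ClC(=O)Cc1ccc(OCOC)c(CC=C(C)C)c1OC | intermediate
11 | methyl 2-acetyl-4-Ar-3-oxobutanoate | COC(=O)C(C(C)=O)C(=O)Cc1ccc(OCOC)c(CC=C(C)C)c1OC | intermediate
12 | methyl 2-acetyl-4-Ar-5-(dimethylamino)-3-oxopent-4-enoate | COC(=O)C(C(C)=O)C(=O)C(=CN(C)C)c1ccc(OCOC)c(CC=C(C)C)c1OC | intermediate
13 | methyl 5-Ar-2-methyl-4-oxo-4H-pyran-3-carboxylate | COC(=O)c1c(C)occ(-c2ccc(OCOC)c(CC=C(C)C)c2OC)c1=O | intermediate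
14 | 2-methylbut-3-en-2-ol | CC(C)(O)C=C | starting material
15 | trimethyl orthoacetate | CC(OC)(OC)OC | starting material
16 | 3-[(1-methoxyethenyl)oxy]-3-methylbut-1-ene | C=C(OC)OC(C)(C)C=C | intermediate
17 | methyl 5-methylhex-4-enoate | COC(=O)CCC=C(C)C | intermediate
18 | N-methoxy-N,5-dimethylhex-4-enamide | CON(C)C(=O)CCC=C(C)C | intermediate
19 | methyl 5-Ar-2-(6-methyl-2-oxohept-5-en-1-yl)-4-oxo-4H-pyran-3-carboxylate | COC(=O)c1c(CC(=O)CCC=C(C)C)occ(-c2ccc(OCOC)c(CC=C(C)C)c2OC)c1=O | intermediate
20 | 3-Ar-5,7-dihydroxy-6-(3-methylbut-2-en-1-yl)-4H-chromen-4-one (4'-O-MOM ether of the target) | COCOc1ccc(-c2coc3cc(O)c(CC=C(C)C)c(O)c3c2=O)c(OC)c1CC=C(C)C | intermediate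
21 | 2'-methoxylupalbigenin, 5,7-dihydroxy-3-[4-hydroxy-2-methoxy-3-(3-methylbut-2-en-1-yl)phenyl]-6-(3-methylbut-2-en-1-yl)-4H-chromen-4-one | COc1c(-c2coc3cc(O)c(CC=C(C)C)c(O)c3c2=O)ccc(O)c1CC=C(C)C | target

**Step count**

Total: 11 steps. Longest linear sequence: 9 steps (steps 1–7, 10, 11); steps 8–9 form the side branch.

**Steps most likely to fail**

1. Step 10 (proposed new method). The stabilised dienolate may be acylated too slowly or at the ring carbon, the base may add to the pyranone and open it, or the keto ester enolate may close through oxygen to a lactone instead of through C6. The fallback leaves the annulation for known deoxybenzoin chemistry; it sets out from acid 8 and rejoins the route at target 21.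
   - Acid 8 is converted with carbonyldiimidazole and MeNH(OMe)·HCl into N-methoxy-N-methyl-2-Ar-acetamide F1.
   - Phloroglucinol is protected (MOMCl, NaH, DMF) as 1,3,5-tris(methoxymethoxy)benzene F2.
   - F2 is lithiated between two MOM-oxy groups (n-BuLi, THF, 0 °C) and added to F1 to give the deoxybenzoin 2-Ar-1-[2,4,6-tris(methoxymethoxy)phenyl]ethan-1-one F3.
   - Brief HCl/MeOH at 0 °C should remove one of the two equivalent, carbonyl-activated ortho MOM groups to give 2-Ar-1-[2-hydroxy-4,6-bis(methoxymethoxy)phenyl]ethan-1-one F4.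
   - Mitsunobu etherification with 3-methylbut-2-en-1-ol gives the prenyl ether 2-Ar-1-[2,4-bis(methoxymethoxy)-6-(3-methylbut-2-en-1-yloxy)phenyl]ethan-1-one F5.
   - Heating in N,N-diethylaniline at about 200 °C should move the prenyl group by para-Claisen–Cope rearrangement to the carbon between the two MOM-oxy groups. This gives 2-Ar-1-[6-hydroxy-2,4-bis(methoxymethoxy)-3-(3-methylbut-2-en-1-yl)phenyl]ethan-1-one F6, whose only free phenol is the one that becomes O1, which fixes the 6-prenyl pattern.
   - DMF dimethyl acetal closes ring C to 3-Ar-5,7-bis(methoxymethoxy)-6-(3-methylbut-2-en-1-yl)-4H-chromen-4-one F7.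
   - HCl/MeOH removes all three MOM groups to give 21.

2. Step 7. The amide acetal may condense at the acetyl methyl instead of the benzylic methylene, the liberated dimethylamine may deacylate the tricarbonyl (retro-Claisen), or the acidic enol may be O-methylated. The fallback places the one-carbon unit on the benzylic carbon before the acetoacetate is acylated; it sets out from acid 8 and rejoins at pyranone 13.
   - Acid 8 is esterified (MeI, K2CO3, DMF) to methyl 2-Ar-acetate F8.
   - Formylation (HCO2Me, NaH, THF) gives methyl 2-Ar-3-hydroxyprop-2-enoate F9.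
   - O-methylation (Me2SO4, K2CO3) gives methyl (E)-2-Ar-3-methoxyprop-2-enoate F10.
   - LiOH in aqueous THF gives (E)-2-Ar-3-methoxyprop-2-enoic acid F11.
   - The α-chloroenamine of step 6 converts it into (E)-2-Ar-3-methoxyprop-2-enoyl chloride F12.
   - Acylation of the MgCl2/pyridine chelate of 9 gives methyl 2-acetyl-4-Ar-5-methoxy-3-oxopent-4-enoate F13.
   - On gentle warming with a trace of acid, the acetyl enol of F13 displaces methoxide by addition–elimination and gives 13 with the ring CH unambiguously next to the aryl-bearing carbon.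

3. Step 1. Alkylation may be spread over C3, C5 and oxygen, and conversion may be low. The fallback fixes the position by directed ortho-metalation; it sets out from 1 and rejoins at aldehyde 5.
   - 1 is mono-protected (MOMCl, K2CO3, acetone) to 2-hydroxy-4-(methoxymethoxy)benzaldehyde F14.
   - Methylation (MeI, K2CO3, DMF) gives 2-methoxy-4-(methoxymethoxy)benzaldehyde F15.
   - Acetalisation (HC(OMe)3, MeOH, PPTS) gives 1-(dimethoxymethyl)-2-methoxy-4-(methoxymethoxy)benzene F16.
   - n-BuLi in THF at 0 °C should lithiate the carbon flanked by the methoxy and MOM-oxy groups; transmetalation with CuBr·SMe2 and alkylation with prenyl bromide 2 gives 1-(dimethoxymethyl)-2-methoxy-4-(methoxymethoxy)-3-(3-methylbut-2-en-1-yl)benzene F17.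
   - PPTS in wet acetone releases aldehyde 5.

**Further compounds**

F1 | step 10 | N-methoxy-N-methyl-2-Ar-acetamide | CON(C)C(=O)Cc1ccc(OCOC)c(CC=C(C)C)c1OC
F2 | step 10 | 1,3,5-tris(methoxymethoxy)benzene | COCOc1cc(OCOC)cc(OCOC)c1
F3 | step 10 | 2-Ar-1-[2,4,6-tris(methoxymethoxy)phenyl]ethan-1-one | COCOc1cc(OCOC)c(C(=O)Cc2ccc(OCOC)c(CC=C(C)C)c2OC)c(OCOC)c1
F4 | step 10 | 2-Ar-1-[2-hydroxy-4,6-bis(methoxymethoxy)phenyl]ethan-1-one | COCOc1cc(O)c(C(=O)Cc2ccc(OCOC)c(CC=C(C)C)c2OC)c(OCOC)c1
F5 | step 10 | 2-Ar-1-[2,4-bis(methoxymethoxy)-6-(3-methylbut-2-en-1-yloxy)phenyl]ethan-1-one | COCOc1cc(OCC=C(C)C)c(C(=O)Cc2ccc(OCOC)c(CC=C(C)C)c2OC)c(OCOC)c1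
F6 | step 10 | 2-Ar-1-[6-hydroxy-2,4-bis(methoxymethoxy)-3-(3-methylbut-2-en-1-yl)phenyl]ethan-1-one | COCOc1cc(O)c(C(=O)Cc2ccc(OCOC)c(CC=C(C)C)c2OC)c(OCOC)c1CC=C(C)C
F7 | step 10 | 3-Ar-5,7-bis(methoxymethoxy)-6-(3-methylbut-2-en-1-yl)-4H-chromen-4-one | COCOc1cc2occ(-c3ccc(OCOC)c(CC=C(C)C)c3OC)c(=O)c2c(OCOC)c1CC=C(C)C
F8 | step 7 | methyl 2-Ar-acetate | COC(=O)Cc1ccc(OCOC)c(CC=C(C)C)c1OC
F9 | step 7 | methyl 2-Ar-3-hydroxyprop-2-enoate (enol of the formyl ester, geometry not defined) | COC(=O)C(=CO)c1ccc(OCOC)c(CC=C(C)C)c1OC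
F10 | step 7 | methyl (E)-2-Ar-3-methoxyprop-2-enoate | CO/C=C(/C(=O)OC)c1ccc(OCOC)c(CC=C(C)C)c1OC
F11 | step 7 | (E)-2-Ar-3-methoxyprop-2-enoic acid | CO/C=C(/C(=O)O)c1ccc(OCOC)c(CC=C(C)C)c1OC
F12 | step 7 | (E)-2-Ar-3-methoxyprop-2-enoyl chloride | CO/C=C(/C(=O)Cl)c1ccc(OCOC)c(CC=C(C)C)c1OC
F13 | step 7 | methyl 2-acetyl-4-Ar-5-methoxy-3-oxopent-4-enoate | CO/C=C(/C(=O)C(C(C)=O)C(=O)OC)c1ccc(OCOC)c(CC=C(C)C)c1OC
F14 | step 1 | 2-hydroxy-4-(methoxymethoxy)benzaldehyde | O=Cc1ccc(OCOC)cc1O
F15 | step 1 | 2-methoxy-4-(methoxymethoxy)benzaldehyde | O=Cc1ccc(OCOC)cc1OC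
F16 | step 1 | 1-(dimethoxymethyl)-2-methoxy-4-(methoxymethoxy)benzene | COC(OC)c1ccc(OCOC)cc1OC
F17 | step 1 | 1-(dimethoxymethyl)-2-methoxy-4-(methoxymethoxy)-3-(3-methylbut-2-en-1-yl)benzene | COC(OC)c1ccc(OCOC)c(CC=C(C)C)c1OC
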